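The readings are simulated with made-up constants.

The readings hold no partner, so its balance cannot be written directly and has to be inferred from the winter run.

all flasks: starting material 0.010 M
- winter: partner 1.5 equiv; run made earlier
- flask: partner 1.00 equiv; time 10 min

winter run (percent of the starting material charged)

| time / min | target / % | starting material / % |
|---|---|---|
| 0.250 | 6.6 | 76.6 |
| 0.417 | 13.0 | 66.2 |
| 0.833 | 28.2 | 48.6 |
| 1.50 | 34.8 | 33.0 |
| 3.00 | 23.0 | 24.2 |

(standard deviation of a reading: 0.5 percentage points)

- the analysis behind the earlier runs scatters by 0.5 percentage points, standard deviation
- a reading or a percentage of target counts all its forms, free or not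

- the moment within 10 min at which there is most target
- the amount of target, in percent of the starting material charged, at that time

1. In the winter run, starting material loses 16 percentage points between 0.833 min and 1.50 min, but 8.8 points from there to 3.00 min, with 24.2% still present. A shrinking supply of partner fits that slowing.

2. The highest winter reading of target is 34.8%, at 1.50 min. Target at its peak per partner charged is then 23.2%, the return on partner, a reading with the scatter of one.

3. With the same return, this flask's 1.00 equiv gives 23.2%. The peak time is held at the winter reading, near 1.50 min. This reckoning commits to those two numbers.

4. The weak link is the assumed constant return: it comes from one run at one charge of partner, so 23.2% stays an estimate that carries this assumption.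

5. The forecast differs: 34% at 2.6 min, higher than the estimate here, holding that “partner starves sooner, which protects target”.

The simulation gives 23.6% at 1.35 min.

    starting material ⇌ open intermediate (K = 0.440, k = 0.0266 s⁻¹)
    partner → second intermediate (k = 0.0357 s⁻¹)
    open intermediate + second intermediate → target (k = 13.0 L mol⁻¹ s⁻¹)
    2 open intermediate → homo product (k = 0.473 L mol⁻¹ s⁻¹)
    second intermediate → decomposed reagent (k = 0.0223 s⁻¹)
    target → over-reaction product (k = 0.0266 s⁻¹)
    crystals ⇌ target, rate k7*(cs7 - [target]) while solid is left; crystals form when [target] > cs7 (solubility = 0.880 mM, k = 0.412 s⁻¹)

The return on partner gave 23.2% for this flask against that 23.6%. In this flask partner, the limiting reagent with 0% left at 10.0 min, has a half-life of 0.32 min by its step to second intermediate, shorter than the 0.43 min of dissolved target going to over-reaction product at 0.324 min. At the best time, partner stands at 5.52% of its charge and over-reaction product at 16.6%. For the neighbour charged with 2.50 equiv of partner, the return gives 58.0%, more than its simulated peak of 47.9%, a return of 19.2%.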